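## Retrosynthetic overview
1. No ring is built. Ring B is bought as tetrabromocatechol 1, with its four Br and both O atoms in place, and ring A is bought as 2'-fluoroacetophenone 2.
2. Diaryl ether C–O bond: SNAr of 1 on 2 gives ketone 3. The acetyl group activates C–F and serves as a latent OH.
3. Ring A C–OH bond: Baeyer–Villiger oxidation of 3 gives acetate 4, and methanolysis gives bisphenol 5.
4. Ring A C–Br bonds come last. OH-directed bromination goes para first (6), then ortho (target 7), and ring B has no free position.
5. Order: join the rings, exchange C for O, brominate.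

Assumption: the SMILES carries no stereodescriptor. The molecule has no stereocentre and its diaryl ether axis rotates freely, so it is achiral and "single enantiomer" calls for no stereocontrol.

## Route

Step 1
Reactants: 1 3,4,5,6-tetrabromobenzene-1,2-diol (tetrabromocatechol); 2 1-(2-fluorophenyl)ethan-1-one (2'-fluoroacetophenone)
Product: 3 1-[2-(2,3,4,5-tetrabromo-6-hydroxyphenoxy)phenyl]ethan-1-one
Conditions: 2 (1.2 equiv), Cs2CO3 (2.5 equiv), DMA, 120 °C, Ar, 16 h; then 1 M HCl
Reagents that add atoms: none
Why: This is a nucleophilic aromatic substitution (SNAr, addition–elimination) in which the ortho-acetyl group activates C–F, the twice-deprotonated catechol attacks through its more basic oxygen, and the phenoxide left in the product is too weak and hindered for a second arylation while its charge shields the C–Br bonds of ring B; no stereocentre is formed.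

Step 2
Reactants: 3 1-[2-(2,3,4,5-tetrabromo-6-hydroxyphenoxy)phenyl]ethan-1-one
Product: 5 3,4,5,6-tetrabromo-2-(2-hydroxyphenoxy)phenol, via aryl acetate 4 (not isolated)
Conditions: mCPBA (3 equiv), TFA (1 equiv), CH2Cl2, 0 °C to rt, dark; then HCl (cat.), MeOH, 60 °C
Reagents that add atoms: mCPBA, OOC(=O)c1cccc(Cl)c1
Why: This is a Baeyer–Villiger oxidation in which the aryl group with its ortho-aryloxy donor migrates in preference to methyl (a methyl ketone is used instead of an aldehyde so that hydride migration to a carboxylic acid cannot compete), followed by acid-catalysed transesterification of the acetate, with the C–Br bonds and the diaryl ether inert and no stereocentre formed.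

Step 3
Reactants: 5 3,4,5,6-tetrabromo-2-(2-hydroxyphenoxy)phenol
Product: 7 3,4,5,6-tetrabromo-2-(3,5-dibromo-2-hydroxyphenoxy)phenol, via para-monobromide 6 (not isolated)
Conditions: Br2 (2.05 equiv), AcOH, rt
Reagents that add atoms: bromine, BrBr
Why: This is an electrophilic aromatic substitution in which ring B has no free position and the free OH of ring A outweighs the electron-poor aryloxy group, so bromine enters para and then ortho to OH, while a third bromination meta to OH is much slower and the stoichiometry stops the reaction at the hexabromide; no stereocentre is formed.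

## Compound list
1 | 3,4,5,6-tetrabromobenzene-1,2-diol (tetrabromocatechol) | Oc1c(O)c(Br)c(Br)c(Br)c1Br | starting material
2 | 1-(2-fluorophenyl)ethan-1-one (2'-fluoroacetophenone) | CC(=O)c1ccccc1F | starting material
3 | 1-[2-(2,3,4,5-tetrabromo-6-hydroxyphenoxy)phenyl]ethan-1-one | CC(=O)c1ccccc1Oc1c(O)c(Br)c(Br)c(Br)c1Br | intermediate
4 | 2-(2,3,4,5-tetrabromo-6-hydroxyphenoxy)phenyl acetate | CC(=O)Oc1ccccc1Oc1c(O)c(Br)c(Br)c(Br)c1Br | intermediate
5 | 3,4,5,6-tetrabromo-2-(2-hydroxyphenoxy)phenol | Oc1ccccc1Oc1c(O)c(Br)c(Br)c(Br)c1Br | intermediate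
6 | 3,4,5,6-tetrabromo-2-(5-bromo-2-hydroxyphenoxy)phenol | Oc1ccc(Br)cc1Oc1c(O)c(Br)c(Br)c(Br)c1Br | intermediate
7 | 3,4,5,6-tetrabromo-2-(3,5-dibromo-2-hydroxyphenoxy)phenol (achiral) | Oc1c(Br)cc(Br)cc1Oc1c(O)c(Br)c(Br)c(Br)c1Br | target

Total step count: 3
Longest linear sequence: 3

## Steps most likely to fail

**Step 1.** The risk is that 1 is a weak, hindered O-nucleophile, 2 is only moderately activated, and hot base may degrade 1.
- The fallback sets out from 1 and comes back at 3. It replaces SNAr by a metal-free O-arylation with a diaryliodonium salt.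
- 2'-Iodoacetophenone is oxidised with mCPBA and TsOH·H2O in MeCN at 77 °C. Trapping with 1,3,5-trimethoxybenzene gives (2-acetylphenyl)(2,4,6-trimethoxyphenyl)iodonium 4-methylbenzenesulfonate F1.
- Compound 1 is deprotonated with KOt-Bu (2 equiv) in THF and treated with F1 at rt to 50 °C.
- Ligand coupling at trivalent iodine transfers the electron-poor, ortho-substituted acetylphenyl group and not the trimethoxyphenyl group. This gives 3 at a temperature where weak, hindered phenoxides still react.

**Step 2.** The risk is that aryl migration is slow for this hindered, weakly donating ring, or that the peracid attacks the free bromophenol.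
- The fallback sets out from 3 and comes back at 5. It replaces the peracid oxidation by a benzylic hydroperoxide (Hock-type) rearrangement.
- MeMgBr (3 equiv, the first consumed by the phenol) in THF at −40 to 0 °C adds to the ketone. The product is 3,4,5,6-tetrabromo-2-[2-(2-hydroxypropan-2-yl)phenoxy]phenol F2.
- H2O2 and BF3·OEt2 in CH2Cl2 at 0 °C convert F2 into 3,4,5,6-tetrabromo-2-[2-(2-hydroperoxypropan-2-yl)phenoxy]phenol F3.
- Under the same acid, F3 undergoes aryl migration to oxygen and collapses to 5.
- Trapping of the benzylic cation by the neighbouring phenol is reversible, and the irreversible rearrangement drains it.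

**Step 3.** The risk is a mixture of penta-, hexa- and heptabromides that is hard to separate.
- The fallback sets out from 1 and comes back at 7. It brings in ring A with both bromines already placed, so no late bromination is needed.
- 1,3-Dibromo-5-fluorobenzene is lithiated with LiN(i-Pr)2 in THF at −78 °C between F and Br. Acylation with N-methoxy-N-methylacetamide gives 1-(2,4-dibromo-6-fluorophenyl)ethan-1-one F4.
- SNAr of 1 on F4 (Cs2CO3, DMA, 100 °C, with fluoride leaving far faster than bromide) gives 1-[2,4-dibromo-6-(2,3,4,5-tetrabromo-6-hydroxyphenoxy)phenyl]ethan-1-one F5.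
- Baeyer–Villiger oxidation (mCPBA, TFA, CH2Cl2) gives 2,4-dibromo-6-(2,3,4,5-tetrabromo-6-hydroxyphenoxy)phenyl acetate F6.
- Acid-catalysed methanolysis of F6 gives 7.

## Further compounds
F1 | step 1 | (2-acetylphenyl)(2,4,6-trimethoxyphenyl)iodonium 4-methylbenzenesulfonate | CC(=O)c1ccccc1[I+]c1c(OC)cc(OC)cc1OC.Cc1ccc(cc1)S(=O)(=O)[O-]
F2 | step 2 | 3,4,5,6-tetrabromo-2-[2-(2-hydroxypropan-2-yl)phenoxy]phenol | CC(C)(O)c1ccccc1Oc1c(O)c(Br)c(Br)c(Br)c1Br
F3 | step 2 | 3,4,5,6-tetrabromo-2-[2-(2-hydroperoxypropan-2-yl)phenoxy]phenol | CC(C)(OO)c1ccccc1Oc1c(O)c(Br)c(Br)c(Br)c1Br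
F4 | step 3 | 1-(2,4-dibromo-6-fluorophenyl)ethan-1-one | CC(=O)c1c(F)cc(Br)cc1Br
F5 | step 3 | 1-[2,4-dibromo-6-(2,3,4,5-tetrabromo-6-hydroxyphenoxy)phenyl]ethan-1-one | CC(=O)c1c(Br)cc(Br)cc1Oc1c(O)c(Br)c(Br)c(Br)c1Br
F6 | step 3 | 2,4-dibromo-6-(2,3,4,5-tetrabromo-6-hydroxyphenoxy)phenyl acetate | CC(=O)Oc1c(Br)cc(Br)cc1Oc1c(O)c(Br)c(Br)c(Br)c1Br
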